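The runs are calculated from invented constants, noise included.

Temperature was the first item: the meeting had dusk at −20 °C and dawn at −35 °C, both stopped at 4.0 min, with the earlier zeta run at −20 °C as evidence.

the same everywhere: catalyst 2.5 mM

| run | left-handed substrate | right-handed substrate | coupling partner | temperature | remark | time |
|---|---|---|---|---|---|---|
| zeta | 0.075 M | 0.075 M | 0.11 M | −20 °C | run made earlier |  |
| dusk | 0.050 M | 0.050 M | 0.110 M | −20 °C |  | 4.0 min |
| dawn | 0.050 M | 0.050 M | 0.110 M | −35 °C |  | 4.0 min |

- zeta (time / s: left-handed product / %, right-handed product / %, left-handed substrate / %): 12.0: 4.7, 0, 45.2; 25.0: 8.5, 0.6, 43.8; 40.0: 11.3, 0.5, 41.8; 50.0: 13.0, 0.9, 40.7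

(standard deviation of a reading: 0.3 percentage points)

- the flask with the highest share of left-handed product in all that became left-handed product or right-handed product ("all alike" if they lie within 1.5 percentage points) (dusk / dawn / all alike)
- share of left-handed product in all that became left-handed product or right-handed product, dusk
- share of left-handed product in all that became left-handed product or right-handed product, dawn

- catalyst is single-handed; left-handed substrate and right-handed substrate are mirror images of each other, charged as a racemate, each of them at the stated concentration
- steps under discussion: coupling partner + catalyst + left-handed substrate -> catalyst + left-handed product; coupling partner + catalyst + right-handed substrate -> catalyst + right-handed product; left-handed substrate <-> right-handed substrate; coupling partner -> decomposed reagent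
- the earlier runs do not show what temperature does; that part of a forecast is a guess

The secretary argued that coupling partner and catalyst enter both coupling rates, so they cancel in the quotient. This gives dQ/dP = s·ρ, where P and Q are left-handed and right-handed product, ρ is right-handed over left-handed substrate, and s is the right-handed coupling constant over the left-handed one. Integrated over the run, this gives Q/P = s·ρm, with ρm the mean of ρ weighted by product formed, so the share of P is one over one plus s·ρm.

At the last zeta reading, with right-handed substrate taken from the balance, the secretary read ρ = 1.12. Since ρ starts at one, she took ρm = 1.06. With Q/P = 0.0692, resting on a Q reading of 0.9% with scatter 0.3 percentage points, the reading gives s = 0.0655, the slow-over-fast ratio of the coupling constants, whose reciprocal is the selectivity factor.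

Her own reckoning for dusk, using the same ρm, was 93.5%. For dawn she guessed that ρm would reach the last zeta ρ, giving 93.2%.

The forecaster gave 94.7% for dusk and 95.2% for dawn, holding of the cold flask that “These effects largely cancel”, and concluded all alike. The secretary's figures stood lower, but her verdict was the same. The meeting named ρ as the thing to watch.

The flasks give 93.4% in dusk and 92.8% in dawn: all alike.

    coupling partner + catalyst + left-handed substrate → catalyst + left-handed product (k = 32.0 /M²/s, Ea = 37.0 kJ/mol)
    coupling partner + catalyst + right-handed substrate → catalyst + right-handed product (k = 2.10 /M²/s, Ea = 36.0 kJ/mol)
    left-handed substrate ⇌ right-handed substrate (k = 0.0210 /s, Ea = 59.0 kJ/mol)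
    coupling partner → decomposed reagent (k = 0.0130 /s, Ea = 64.0 kJ/mol)
    (constants at −20 °C)

In dawn at 1.64 min, coupling partner goes to decomposed reagent 1.8 times as fast as into left-handed coupling, and at 4.00 min its half-life by decomposition, 6.0 min, is shorter than the 8.3 min of left-handed substrate by coupling. That decomposition leaves the dawn share unchanged within the margin. Dawn's ρ at 4.00 min is 1.22, and s then gives 92.6% beside the 92.8% found. In the neighbour flask, dawn with 0.28 M of coupling partner, ρ at 4.00 min is 1.66, so s gives 90.2%, and that flask gave 91.4%.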